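The vessel was a closed, stirred, isothermal flask in which free catalyst had to carry substrate and partner to target while the partner also decayed by itself.

substrate 0.40 M; partner 0.360 M; free catalyst 8.0 mM; impurity 0.90 mM

    partner → decomposed reagent (k1 = 0.00127 /s)
    free catalyst + open intermediate ⇌ catalyst intermediate (K2 = 100 /M, k2 = 0.197 /M/s)
    substrate + free catalyst ⇌ free catalyst + open intermediate (K3 = 7.1, k3 = 0.102 /M/s)
    partner + catalyst intermediate → free catalyst + target (k4 = 0.0783 /M/s)
    free catalyst + impurity → spent catalyst (k5 = 15.0 /M/s)

- the form that holds most of the catalyst when 30% of the substrate are converted (spent catalyst / free catalyst / catalyst intermediate)
- its share of the catalyst then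
- apparent order in free catalyst when 30% of the substrate are converted (percent change of the rate of making target for one percent more free catalyst charged)
- apparent order in partner when 30% of the substrate are converted (percent change of the rate of making target for one percent more partner charged)

I turned the question round: what would the numbers need for partner to go mostly into target, and for free catalyst to be the resting state? Partner is the limiting reagent, 0.360 M against 0.40 M of substrate, so I wrote its balance:

−d[partner]/dt = (0.00127 /s + 0.0783 /M/s · [catalyst intermediate]) · [partner]

Target would win with [catalyst intermediate] above 16.2 mM. I counted the impurity as removing its own amount of catalyst, which leaves 7.10 mM live, less than that. So I took as my measure the diversion ratio, the first-order decay of partner over its use by the target step with all live catalyst as catalyst intermediate: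

ratio = 2.28, target at most 0.110 M

Then I supposed about half the live catalyst worked as catalyst intermediate, which doubles the ratio, and went to the 30% mark at 0.217 h:

[partner] ≈ 0.108 M
target ≈ 0.0453 M
[open intermediate] ≈ 0.0747 M

Free catalyst would lead if catalyst intermediate formed more slowly than it left, a ratio below one. Mine was 1.42, which made catalyst intermediate the largest form, at 52.0%.

The target step carries [partner] to the first power, so, holding [catalyst intermediate] fixed as an assumption, I expected an order of 1.00. For the catalyst I could give a floor: one percent more charged is 1.13 percent more live catalyst. My reckoning stopped there.

The forecast named catalyst intermediate at 52%, with orders 1.8 in catalyst and 0.8 in partner, holding that “more catalyst or partner means less partner lost to decomposition by the time 30% conversion is reached”.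

The simulation gave catalyst intermediate at 52.9%, beside 35.8% free catalyst and 11.2% spent catalyst, with orders 2.1 and 1.0.

At 0.123 h decomposition used partner 5.4 times as fast as the target step, above the diversion ratio of 2.28, and by 2.50 h partner stood at 0%, with >99.9% of its decomposition behind it. Target then stood at 14.1% of the substrate charged, under the ceiling of 27.5%, while open intermediate rose to 52.0% at 5.00 h.

(All constants are assumed; the flask was simulated.)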